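**Strategy.** Disconnection: the ring-fusion bond C1–C6 and the diol bond C8–C9 (oplopane numbering: C1/C6 fusion carbons, C7 carries the oxirane, C8 the free OH, C9 the enoate, C10 the methylidene). Both bonds end at a neighbour of C10, so with C10 as a ketone C1 and C9 are its two α-carbons and C6–C7–C8 is an enal. One amine-catalysed Michael/aldol domino of an acyclic 1-acyloxy-2-ketone that carries a 2-isopropenyl enal closes the cyclopentane (C1–C6) and the cyclohexane (C8–C9) and sets C1, C6, C7 and C9. C10 methylenation, ester-assisted inversion of C8 and a C8–OH-directed epoxidation finish the synthesis.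

Key step: step 13

Assumption: pent-4-ynal, (2-methylallyl)triphenylphosphonium chloride and (E)-3-methylpent-2-enoic acid are taken as purchasable; the oplopane numbering above is used for all intermediates, and the (E)-enal geometry drawn for 15–19 is the expected Wittig outcome.

Step 1
Reactants: 1 (R)-4-benzyloxazolidin-2-one; 2 (E)-but-2-enoyl chloride
Product: 3 (R)-4-benzyl-3-[(E)-but-2-enoyl]oxazolidin-2-one
Conditions: n-BuLi, THF, −78 °C; then 2, −78 → 0 °C
Reagents that add atoms: none
Why: N-acylation of the lithiated oxazolidinone by the acid chloride (auxiliary acylation); no stereocentre is formed.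

Step 2
Reactants: 3 (R)-4-benzyl-3-[(E)-but-2-enoyl]oxazolidin-2-one; 4 pent-4-ynal
Product: 5 (R)-4-benzyl-3-[(2R,3S)-2-ethenyl-3-hydroxyhept-6-ynoyl]oxazolidin-2-one
Conditions: Bu2BOTf, Et3N, CH2Cl2, −78 → 0 °C; 4, −78 → 0 °C; pH 7 buffer, MeOH, H2O2
Reagents that add atoms: none
Why: Evans syn aldol: soft enolisation gives the boron (Z)-dienolate, which reacts at its α-carbon through a closed chair transition state on the face opposite the benzyl group, so oplopane C3 and C5 (3S,2R in 5) are set together as the syn pair.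

Step 3
Reactants: 5 (R)-4-benzyl-3-[(2R,3S)-2-ethenyl-3-hydroxyhept-6-ynoyl]oxazolidin-2-one
Product: 6 (2R,3S)-2-ethenyl-3-hydroxy-N-methoxy-N-methylhept-6-ynamide
Conditions: AlMe3, MeNH(OMe)·HCl, CH2Cl2, −20 → 0 °C
Reagents that add atoms: N,O-dimethylhydroxylamine hydrochloride, CNOC.Cl
Why: Weinreb aminolysis of the imide by the aluminium amide formed in situ, directed by the free β-hydroxyl; the auxiliary is released and the α-stereocentre is untouched.

Step 4
Reactants: 6 (2R,3S)-2-ethenyl-3-hydroxy-N-methoxy-N-methylhept-6-ynamide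
Product: 7 (3R,4S)-3-ethenyl-4-hydroxyoct-7-yn-2-one
Conditions: MeMgBr (excess), THF, −78 → −20 °C; aq. NH4Cl at −20 °C
Reagents that add atoms: methylmagnesium bromide, C[Mg]Br
Why: Weinreb ketone synthesis: the chelated tetrahedral adduct stops at the ketone stage, and the cold buffered quench should keep the β,γ-unsaturated ketone from conjugating or epimerising at C5.

Step 5
Reactants: 7 (3R,4S)-3-ethenyl-4-hydroxyoct-7-yn-2-one
Product: 8 (2S,3S,4S)-3-ethenyloct-7-yne-2,4-diol
Conditions: Me4NBH(OAc)3, MeCN/AcOH (1:1), −30 °C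
Reagents that add atoms: none
Why: Evans–Saksena reduction: the C3 hydroxyl binds the acetoxyborohydride and delivers hydride intramolecularly through a chair, which gives the 1,3-anti diol and sets C4 as (S).

Step 6
Reactants: 8 (2S,3S,4S)-3-ethenyloct-7-yne-2,4-diol
Product: 9 (2S,3S,4S)-3-ethenyl-2,4-bis(triethylsilyloxy)oct-7-yne
Conditions: TESOTf, 2,6-lutidine, CH2Cl2, −78 → 0 °C
Reagents that add atoms: triethylsilyl trifluoromethanesulfonate, CC[Si](CC)(CC)OS(=O)(=O)C(F)(F)F
Why: Silylation with the silyl triflate and a hindered base; silyl ethers are used here because, unlike the final acetates, they are not lost by β-elimination from the aldehyde of step 7.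

Step 7
Reactants: 9 (2S,3S,4S)-3-ethenyl-2,4-bis(triethylsilyloxy)oct-7-yne
Product: 10 (2S,3S)-3-(triethylsilyloxy)-2-[(1S)-1-(triethylsilyloxy)ethyl]hept-6-ynal
Conditions: O3, CH2Cl2, −78 °C (Sudan III end point); PPh3, −78 °C → rt
Reagents that add atoms: ozone, [O-][O+]=O
Why: Ozonolysis with reductive work-up cleaves the only alkene, which reacts far faster than the terminal alkyne when the ozone dose is limited by the indicator; C5 is untouched.

Step 8
Reactants: 11 (2-methylallyl)triphenylphosphonium chloride; 12 ethyl formate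
Product: 14 3-methyl-2-(triphenylphosphoranylidene)but-3-enal, via (2-methylallylidene)triphenylphosphorane 13 (not isolated)
Conditions: NaHMDS (2 equiv), THF, −78 → 0 °C; then 12, 0 °C → rt
Reagents that add atoms: none
Why: C-formylation of a phosphorus ylide with a formate ester; the second equivalent of base converts the acylphosphonium salt into the stabilised formyl ylide.

Step 9
Reactants: 10 (2S,3S)-3-(triethylsilyloxy)-2-[(1S)-1-(triethylsilyloxy)ethyl]hept-6-ynal; 14 3-methyl-2-(triphenylphosphoranylidene)but-3-enal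
Product: 15 (2E,4S,5S)-2-(prop-1-en-2-yl)-5-(triethylsilyloxy)-4-[(1S)-1-(triethylsilyloxy)ethyl]non-2-en-8-ynal
Conditions: toluene, 90 °C
Reagents that add atoms: none
Why: Wittig olefination with a stabilised α-substituted formyl ylide, which should give the (E)-enal (formyl trans to C5) and is too weakly basic to epimerise C5.

Step 10
Reactants: 15 (2E,4S,5S)-2-(prop-1-en-2-yl)-5-(triethylsilyloxy)-4-[(1S)-1-(triethylsilyloxy)ethyl]non-2-en-8-ynal
Product: 16 (2E,4S,5S)-5-hydroxy-4-[(1S)-1-hydroxyethyl]-2-(prop-1-en-2-yl)non-2-en-8-ynal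
Conditions: HF·pyridine, pyridine, THF, 0 °C → rt
Reagents that add atoms: none
Why: Fluoride-mediated cleavage of both silyl ethers under pyridine buffering leaves enal, diene and alkyne alone; the (E)-geometry keeps the free hydroxyls from lactolising onto the aldehyde.

Step 11
Reactants: 16 (2E,4S,5S)-5-hydroxy-4-[(1S)-1-hydroxyethyl]-2-(prop-1-en-2-yl)non-2-en-8-ynal
Product: 17 (2E,4S,5S)-5-acetoxy-4-[(1S)-1-acetoxyethyl]-2-(prop-1-en-2-yl)non-2-en-8-ynal
Conditions: Ac2O, pyridine, DMAP (cat.), CH2Cl2, 0 °C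
Reagents that add atoms: acetic anhydride, CC(=O)OC(C)=O
Why: DMAP-catalysed acetylation installs the two acetates of the target now that C5 is only a γ-position of the enal and no longer α to an aldehyde.

Step 12
Reactants: 17 (2E,4S,5S)-5-acetoxy-4-[(1S)-1-acetoxyethyl]-2-(prop-1-en-2-yl)non-2-en-8-ynal; 18 (E)-3-methylpent-2-enoic acid
Product: 19 (5S,6S,7E)-5-acetoxy-6-[(1S)-1-acetoxyethyl]-8-formyl-9-methyl-2-oxodeca-7,9-dien-1-yl (2E)-3-methylpent-2-enoate
Conditions: (Mor-DalPhos)AuNTf2 (5 mol %), 8-methylquinoline N-oxide, PhCl, rt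
Reagents that add atoms: 8-methylquinoline N-oxide, Cc1cccc2ccc[n+]([O-])c12
Why: Gold-catalysed oxidation of the terminal alkyne by the N-oxide gives an α-oxo gold carbene at C9 that inserts into the O–H bond of the acid, so the ketone oxygen goes to the internal carbon C10 and the ester to C9 in one step.

Step 13
Reactants: 19 (5S,6S,7E)-5-acetoxy-6-[(1S)-1-acetoxyethyl]-8-formyl-9-methyl-2-oxodeca-7,9-dien-1-yl (2E)-3-methylpent-2-enoate
Product: 21 C8-axial hydrindanone ketol, via Michael adduct 20 (not isolated)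
Conditions: pyrrolidine (0.3 equiv), AcOH (0.3 equiv), CH2Cl2 (0.02 M), −20 °C → rt
Reagents that add atoms: none
Why: Pyrrolidine condenses with the C10 ketone, and of the two enamines only the C1 enamine can reach the enal β-carbon C6, in a 5-exo-trig Michael addition that closes the cyclopentane and gives keto-aldehyde 20 (the C9 enamine would need a seven-membered ring); the C10 iminium then tautomerises to the C9 (E)-enamine, which adds to the C8 aldehyde in a 6-(enolendo)-exo-trig aldol that closes the cyclohexane. The closest known reactions are amine-catalysed intramolecular Michael additions and the Michael/aldol domino (Robinson- and Hajos–Parrish-type) that annulates a ketone through both α-carbons. C6 is set by A(1,3) strain between the C7 isopropenyl group and C5 (C5–H eclipses the alkene, so C1 attacks anti to the acetoxyethyl group), and C1 ends trans to C6 because this α-keto centre equilibrates through the enamine to the trans-1,2-disubstituted cyclopentane. C7, still α to the aldehyde in 20, epimerises through its enol and is funnelled through the chair transition state with an equatorial isopropenyl group. C9 follows from the (E)-enamine (acyloxy trans to nitrogen, avoiding A(1,3) strain with the pyrrolidine ring), which places the acyloxy group axial (β), and C8 from the acid-bridged closed transition state with the aldehyde oxygen gauche to the iminium carbon, which should give the axial (α) alcohol trans to the C9 ester; this C8 centre is deliberately inverted in step 15. The step needs the aldol to outrun amine-induced drift of the isopropenyl double bond into conjugation and epimerisation at C9, which the intramolecular six-membered closure, the α-branching of the aldehyde, low temperature and a short reaction time should secure.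

Step 14
Reactants: 21 C8-axial hydrindanone ketol
Product: 22 C8-axial 10-methylidene alcohol
Conditions: Zn, CH2Br2, TiCl4 (reagent pre-aged in THF); CH2Cl2, 0 °C → rt
Reagents that add atoms: dibromomethane, BrCBr
Why: Takai–Lombardo methylenation with the non-basic gem-dizinc/titanium reagent converts hindered enolisable ketones into methylidene groups without epimerising C1 or C9 and does not attack esters.

Step 15
Reactants: 22 C8-axial 10-methylidene alcohol
Product: 24 C8-equatorial alcohol (8-epimer of 22), via C8 triflate 23 (not isolated)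
Conditions: Tf2O, 2,6-di-tert-butyl-4-methylpyridine, CH2Cl2, −40 °C; then H2O/THF, NaHCO3, 0 °C
Reagents that add atoms: water, O
Why: Inversion by anchimeric assistance: the axial C8 triflate is displaced from the rear by the antiperiplanar C9 ester carbonyl to give a cis-fused 1,3-dioxolan-2-ylium ion, and hydrolysis of the resulting orthoacid opens to the axial ester and equatorial alcohol, so C8 becomes (R) with the ester still on C9.

Step 16
Reactants: 24 C8-equatorial alcohol
Product: 25 target
Conditions: VO(acac)2 (5 mol %), t-BuOOH (decane), CH2Cl2, 0 °C → rt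
Reagents that add atoms: tert-butyl hydroperoxide, CC(C)(C)OO
Why: Vanadium-catalysed hydroxyl-directed epoxidation of a homoallylic alcohol: the equatorial C8–OH is gauche to the C7 isopropenyl group but antiperiplanar to C9–C10, so only the isopropenyl alkene can be reached, and delivery through a chair-like vanadate with C7–H eclipsing the C=CH2 bond should give the (11S)-epoxide.

**Compound list**

1 | (R)-4-benzyloxazolidin-2-one | O=C1N[C@H](Cc2ccccc2)CO1 | starting material
2 | (E)-but-2-enoyl chloride | C/C=C/C(=O)Cl | starting material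
3 | (R)-4-benzyl-3-[(E)-but-2-enoyl]oxazolidin-2-one | C/C=C/C(=O)N1[C@H](Cc2ccccc2)COC1=O | intermediate
4 | pent-4-ynal | C#CCCC=O | starting material
5 | (R)-4-benzyl-3-[(2R,3S)-2-ethenyl-3-hydroxyhept-6-ynoyl]oxazolidin-2-one | C#CCC[C@H](O)[C@@H](C=C)C(=O)N1[C@H](Cc2ccccc2)COC1=O | intermediate
6 | (2R,3S)-2-ethenyl-3-hydroxy-N-methoxy-N-methylhept-6-ynamide | C#CCC[C@H](O)[C@@H](C=C)C(=O)N(C)OC | intermediate
7 | (3R,4S)-3-ethenyl-4-hydroxyoct-7-yn-2-one | C#CCC[C@H](O)[C@@H](C=C)C(C)=O | intermediate
8 | (2S,3S,4S)-3-ethenyloct-7-yne-2,4-diol | C#CCC[C@H](O)[C@@H](C=C)[C@H](C)O | intermediate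
9 | (2S,3S,4S)-3-ethenyl-2,4-bis(triethylsilyloxy)oct-7-yne | C#CCC[C@H](O[Si](CC)(CC)CC)[C@@H](C=C)[C@H](C)O[Si](CC)(CC)CC | intermediate
10 | (2S,3S)-3-(triethylsilyloxy)-2-[(1S)-1-(triethylsilyloxy)ethyl]hept-6-ynal | C#CCC[C@H](O[Si](CC)(CC)CC)[C@@H](C=O)[C@H](C)O[Si](CC)(CC)CC | intermediate
11 | (2-methylallyl)triphenylphosphonium chloride | C=C(C)C[P+](c1ccccc1)(c1ccccc1)c1ccccc1.[Cl-] | starting material
12 | ethyl formate | CCOC=O | starting material
13 | (2-methylallylidene)triphenylphosphorane (not isolated) | C=C(C)C=P(c1ccccc1)(c1ccccc1)c1ccccc1 | intermediate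
14 | 3-methyl-2-(triphenylphosphoranylidene)but-3-enal | C=C(C)C(C=O)=P(c1ccccc1)(c1ccccc1)c1ccccc1 | intermediate
15 | (2E,4S,5S)-2-(prop-1-en-2-yl)-5-(triethylsilyloxy)-4-[(1S)-1-(triethylsilyloxy)ethyl]non-2-en-8-ynal | C#CCC[C@H](O[Si](CC)(CC)CC)[C@@H](/C=C(/C=O)C(C)=C)[C@H](C)O[Si](CC)(CC)CC | intermediate
16 | (2E,4S,5S)-5-hydroxy-4-[(1S)-1-hydroxyethyl]-2-(prop-1-en-2-yl)non-2-en-8-ynal | C#CCC[C@H](O)[C@@H](/C=C(/C=O)C(C)=C)[C@H](C)O | intermediate
17 | (2E,4S,5S)-5-acetoxy-4-[(1S)-1-acetoxyethyl]-2-(prop-1-en-2-yl)non-2-en-8-ynal | C#CCC[C@H](OC(C)=O)[C@@H](/C=C(/C=O)C(C)=C)[C@H](C)OC(C)=O | intermediate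
18 | (E)-3-methylpent-2-enoic acid | CC/C(C)=C/C(=O)O | starting material
19 | (5S,6S,7E)-5-acetoxy-6-[(1S)-1-acetoxyethyl]-8-formyl-9-methyl-2-oxodeca-7,9-dien-1-yl (2E)-3-methylpent-2-enoate | CC/C(C)=C/C(=O)OCC(=O)CC[C@H](OC(C)=O)[C@@H](/C=C(/C=O)C(C)=C)[C@H](C)OC(C)=O | intermediate
20 | 2-[(1R,2S,3S,4S)-4-acetoxy-3-[(1S)-1-acetoxyethyl]-2-[(2R)-3-methyl-1-oxobut-3-en-2-yl]cyclopentyl]-2-oxoethyl (2E)-3-methylpent-2-enoate (Michael adduct, not isolated; C7 equilibrates) | CC/C(C)=C/C(=O)OCC(=O)[C@@H]1C[C@H](OC(C)=O)[C@H]([C@H](C)OC(C)=O)[C@H]1[C@H](C(C)=C)C=O | intermediate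
21 | (1S)-1-[(1S,2S,3aR,5R,6S,7R,7aR)-2-acetoxy-6-hydroxy-5-{[(2E)-3-methylpent-2-enoyl]oxy}-4-oxo-7-(prop-1-en-2-yl)octahydro-1H-inden-1-yl]ethyl acetate (trans-fused; C8–OH axial α, C9 ester axial β) | O=C1[C@@H]2C[C@H](OC(C)=O)[C@H]([C@H](C)OC(C)=O)[C@H]2[C@H](C(C)=C)[C@H](O)[C@H]1OC(=O)/C=C(\C)CC | intermediate
22 | (1S)-1-[(1S,2S,3aR,5S,6S,7R,7aR)-2-acetoxy-6-hydroxy-5-{[(2E)-3-methylpent-2-enoyl]oxy}-4-methylidene-7-(prop-1-en-2-yl)octahydro-1H-inden-1-yl]ethyl acetate (C8–OH axial) | C=C1[C@@H]2C[C@H](OC(C)=O)[C@H]([C@H](C)OC(C)=O)[C@H]2[C@H](C(C)=C)[C@H](O)[C@H]1OC(=O)/C=C(\C)CC | intermediate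
23 | C8 trifluoromethanesulfonate of 22 (not isolated) | C=C1[C@@H]2C[C@H](OC(C)=O)[C@H]([C@H](C)OC(C)=O)[C@H]2[C@H](C(C)=C)[C@H](OS(=O)(=O)C(F)(F)F)[C@H]1OC(=O)/C=C(\C)CC | intermediate
24 | (1S)-1-[(1S,2S,3aR,5S,6R,7R,7aR)-2-acetoxy-6-hydroxy-5-{[(2E)-3-methylpent-2-enoyl]oxy}-4-methylidene-7-(prop-1-en-2-yl)octahydro-1H-inden-1-yl]ethyl acetate (C8–OH equatorial β) | C=C1[C@@H]2C[C@H](OC(C)=O)[C@H]([C@H](C)OC(C)=O)[C@H]2[C@H](C(C)=C)[C@@H](O)[C@H]1OC(=O)/C=C(\C)CC | intermediate
25 | (1S)-1-[(1S,2S,3aR,5S,6R,7S,7aS)-2-acetoxy-6-hydroxy-5-{[(2E)-3-methylpent-2-enoyl]oxy}-4-methylidene-7-[(2S)-2-methyloxiran-2-yl]octahydro-1H-inden-1-yl]ethyl acetate | C=C1[C@@H]2C[C@H](OC(C)=O)[C@H]([C@H](C)OC(C)=O)[C@H]2[C@H]([C@@]2(C)CO2)[C@@H](O)[C@H]1OC(=O)/C=C(\C)CC | target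

**Step count.** Total: 16 steps. Longest linear sequence: 15 steps (1 → 25 through steps 1–7 and 9–16; step 8 is a one-step side branch).

**Steps most likely to fail**

Step 13. Once the Michael closure has made the C8 aldehyde, the amine may also condense there and move the isopropenyl double bond into conjugation; the aldol may stall or reverse, and C9 may epimerise through the enamine. The fallback gives up the single-flask domino for a two-stage closure. It sets out from 19: the Michael cyclisation is run alone (pyrrolidine/AcOH, −20 °C, early acidic quench) and keto-aldehyde 20 is isolated. Compound 20 is then enolised with (c-Hex)2BCl/Et3N in Et2O at −78 °C to the C9 (E)-enol borinate, whose boron-bridged closed aldol should give the same axial C8 alkoxide and axial C9 ester. Buffered H2O2 work-up brings the route back at 21; no new compound is needed.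

Step 15. Base-induced elimination of the axial triflate toward C7 (its axial hydrogen is antiperiplanar), or ionisation and rearrangement, may outrun ester participation, and the orthoacid may open to the C8 ester instead. The fallback replaces substitution by redox inversion. It sets out from 22: Dess–Martin periodinane (CH2Cl2, NaHCO3, 0 °C) gives the C8 ketone F1. Luche reduction (NaBH4, CeCl3, MeOH, −78 °C) should then deliver hydride axially from the α-face, the β-face being screened by the axial C9 ester, and gives the equatorial alcohol, coming back at 24.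

Step 9. The doubly β-branched aldehyde may add too slowly to the hindered stabilised ylide, so that prolonged heating erodes the C5 configuration or the alkene geometry. The fallback builds the enal at the ester oxidation level. It sets out from 10: the γ-deprotonated phosphonate ethyl 2-(diethoxyphosphoryl)-3-methylbut-2-enoate F2 (made by Knoevenagel condensation of triethyl phosphonoacetate with acetone, TiCl4/pyridine) undergoes a Horner–Wadsworth–Emmons reaction (NaH, THF, −78 → 0 °C) to the diene ester F3. DIBAL-H (CH2Cl2, −78 °C) gives the dienol F4, and MnO2 (CH2Cl2, rt) oxidises it to the enal, coming back at 15.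

**Further compounds**

F0 | step 13 | none | none
F1 | step 15 | (1S)-1-[(1S,2S,3aR,5S,7R,7aS)-2-acetoxy-5-{[(2E)-3-methylpent-2-enoyl]oxy}-4-methylidene-6-oxo-7-(prop-1-en-2-yl)octahydro-1H-inden-1-yl]ethyl acetate (C8 ketone) | C=C1[C@@H]2C[C@H](OC(C)=O)[C@H]([C@H](C)OC(C)=O)[C@H]2[C@H](C(C)=C)C(=O)[C@H]1OC(=O)/C=C(\C)CC
F2 | step 9 | ethyl 2-(diethoxyphosphoryl)-3-methylbut-2-enoate | CCOC(=O)C(=C(C)C)P(=O)(OCC)OCC
F3 | step 9 | ethyl (2E,4S,5S)-2-(prop-1-en-2-yl)-5-(triethylsilyloxy)-4-[(1S)-1-(triethylsilyloxy)ethyl]non-2-en-8-ynoate | C#CCC[C@H](O[Si](CC)(CC)CC)[C@@H](/C=C(/C(=O)OCC)C(C)=C)[C@H](C)O[Si](CC)(CC)CC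
F4 | step 9 | (2E,4S,5S)-2-(prop-1-en-2-yl)-5-(triethylsilyloxy)-4-[(1S)-1-(triethylsilyloxy)ethyl]non-2-en-8-yn-1-ol | C#CCC[C@H](O[Si](CC)(CC)CC)[C@@H](/C=C(/CO)C(C)=C)[C@H](C)O[Si](CC)(CC)CC
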